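**Plan**

- Retrosynthesis: the thirteen methoxymethyl (MOM) groups are removed first; then the two inner bridge bonds, CH2–ring B and CH2–ring D, are cut. Both methylene carbons stay on ring C as benzylic zinc sites, and two identical bromo A–B dimers result. Each dimer is cut at its A–B bridge into a ring B quinone-methide precursor and butyrylfilicinic acid (ring A).
- Enabling feature: a mirror plane passes through ring C, so the C–CH2–B and C–CH2–D bonds are equivalent. Each joins a bridge carbon to a ring carbon of B or D that lies between two oxygen-bearing carbons and is innately nucleophilic. With all thirteen hydroxyls capped no ortho-quinone methide can form, so these bonds have to be made, twice in one operation, by an irreversible palladium coupling of inverted polarity.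
- Forward order: rings A, B and C all derive from butyrylphloroglucinol (gem-dimethylation, monobromination and diformylation respectively). A and B are joined by the innate quinone-methide pathway and the dimer is protected; ring C is taken to its bis(benzylic zinc chloride); one double coupling assembles A–B–C–D–E; acid removes the MOM groups.
- Stereochemistry: the target has no stereocentre and no stereogenic double bond, so nothing has to be set.

Key step: step 11

Assumption: exhaustive O-alkylation of a filicinic-acid ring is drawn as the bis-enol ether at the two oxygens flanking the bridge carbon (as in 8); a regioisomeric bis-enol ether would couple in the same way and give the same triketone in step 12.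

**Route**

Step 1
Reactants: 1 butyrylphloroglucinol
Product: 3 butyrylfilicinic acid, via 3-methylbutyrylphloroglucinol 2 (not isolated)
Conditions: NaOMe (3.5 equiv), MeI (2.2 equiv), MeOH, 0 °C to rt
Reagents that add atoms: iodomethane, CI
Why: Enolate C-alkylation of the phloroglucinol polyanion, in which the first methyl group enters a free ring carbon to give 2 and the second enters the same, now most electron-rich carbon, dearomatising the ring to the gem-dimethyl β-triketone (the classical preparation of acylfilicinic acids, with over- and under-methylated by-products removed by chromatography).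

Step 2
Reactants: 1 butyrylphloroglucinol
Product: 4 1-(3-bromo-2,4,6-trihydroxyphenyl)butan-1-one
Conditions: NBS (1.0 equiv, slow addition), MeCN, −20 °C
Reagents that add atoms: N-bromosuccinimide, O=C1CCC(=O)N1Br
Why: Electrophilic aromatic bromination of one of the two equivalent free ring positions, held at the monobromide by stoichiometry and low temperature; the bromine blocks one nucleophilic site and serves later as the coupling handle.

Step 3
Reactants: 4 1-(3-bromo-2,4,6-trihydroxyphenyl)butan-1-one
Product: 5 1-{3-bromo-5-[(dimethylamino)methyl]-2,4,6-trihydroxyphenyl}butan-1-one (ring B Mannich base)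
Conditions: aq. CH2O (1.1 equiv), aq. Me2NH (1.2 equiv), EtOH, 0 °C to rt
Reagents that add atoms: formaldehyde, C=O; dimethylamine, CNC
Why: Mannich aminomethylation of the only remaining free ring carbon of an acylphloroglucinol, which can give a single regioisomer because bromine occupies the other site.

Step 4
Reactants: 5 ring B Mannich base; 3 butyrylfilicinic acid (1.3 equiv)
Product: 7 bromo A–B dimer, via ortho-quinone methide 6 (not isolated)
Conditions: 1,4-dioxane, 90 °C, N2 stream to carry off Me2NH
Reagents that add atoms: none
Why: Thermal loss of dimethylamine from the ortho-hydroxybenzylamine gives quinone methide 6, which is trapped in a Michael addition by the free enolic ring carbon of 3 and rearomatises (Mannich-base-mediated methylene bridging of phloroglucinols).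

Step 5
Reactants: 7 bromo A–B dimer
Product: 8 penta-O-methoxymethyl bromo A–B dimer
Conditions: MOMCl (6 equiv), NaH (5.5 equiv, added in portions to substrate and MOMCl), THF–DMF, −10 to 0 °C
Reagents that add atoms: chloromethyl methyl ether, COCCl
Why: Williamson-type O-alkylation of three phenoxide and two enolate oxygens by a hard α-chloro ether, which favours O over C, with the alkylating agent present from the start so that each anion is capped before the bridge can undergo retro-Michael cleavage.

Step 6
Reactants: 1 butyrylphloroglucinol
Product: 10 5-butanoyl-2,4,6-trihydroxybenzene-1,3-dicarbaldehyde, via bis(chloro ether) 9 (not isolated)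
Conditions: Cl2CHOMe (3 equiv), TiCl4 (5 equiv), CH2Cl2, 0 °C to rt; then aq. HCl
Reagents that add atoms: dichloromethyl methyl ether, COC(Cl)Cl; water, O
Why: Rieche formylation, in which TiCl4 ionises the dichloromethyl ether to a chloro(methoxy)carbenium ion that substitutes both free, titanium-phenoxide-activated ring carbons without touching the enolisable ketone, and aqueous acid hydrolyses the α-chloro ethers 9 to aldehydes.

Step 7
Reactants: 10 5-butanoyl-2,4,6-trihydroxybenzene-1,3-dicarbaldehyde
Product: 11 5-butanoyl-2,4,6-tris(methoxymethoxy)benzene-1,3-dicarbaldehyde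
Conditions: NaH (3.3 equiv), MOMCl (3.6 equiv), DMF, 0 °C
Reagents that add atoms: chloromethyl methyl ether, COCCl
Why: O-alkylation (MOM ether formation) of the three strongly acidic, carbonyl-chelated phenols through their sodium phenoxides; no ring carbon is free for C-alkylation.

Step 8
Reactants: 11 5-butanoyl-2,4,6-tris(methoxymethoxy)benzene-1,3-dicarbaldehyde
Product: 12 1-[3,5-bis(hydroxymethyl)-2,4,6-tris(methoxymethoxy)phenyl]butan-1-one
Conditions: NaBH4 (1.0 equiv), THF–MeOH, −40 to −20 °C
Reagents that add atoms: none
Why: Chemoselective borohydride reduction of the two aldehydes in the presence of the much less electrophilic aryl ketone, which is flanked by two ortho substituents and twisted out of conjugation.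

Step 9
Reactants: 12 1-[3,5-bis(hydroxymethyl)-2,4,6-tris(methoxymethoxy)phenyl]butan-1-one
Product: 13 1-[3,5-bis(chloromethyl)-2,4,6-tris(methoxymethoxy)phenyl]butan-1-one
Conditions: PPh3 (2.4 equiv), NCS (2.4 equiv), THF, 0 °C to rt
Reagents that add atoms: N-chlorosuccinimide, O=C1CCC(=O)N1Cl
Why: Appel-type chlorination of the benzylic alcohols through alkoxyphosphonium ions under neutral, HCl-free conditions that leave the acid-labile MOM ethers intact.

Step 10
Reactants: 13 1-[3,5-bis(chloromethyl)-2,4,6-tris(methoxymethoxy)phenyl]butan-1-one
Product: 14 ring C bis(benzylic zinc chloride), used as its LiCl-complexed THF solution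
Conditions: Zn dust (3 equiv, activated with BrCH2CH2Br and Me3SiCl), LiCl (3 equiv), THF, 25 °C
Reagents that add atoms: zinc, [Zn]
Why: LiCl-promoted direct insertion of zinc metal into benzylic C–Cl bonds, a method that tolerates ketones; the meta relationship of the two sites excludes xylylene-type elimination.

Step 11
Reactants: 14 ring C bis(benzylic zinc chloride); 8 penta-O-methoxymethyl bromo A–B dimer (2.2 equiv)
Product: 16 trideca-O-methoxymethyl pentaalbaspidin BBBBB, via mono-coupled benzylic zinc chloride 15 (not isolated)
Conditions: Pd(OAc)2 (5 mol %), SPhos [dicyclohexyl(2',6'-dimethoxybiphenyl-2-yl)phosphine] (10 mol %), THF, slow addition of 14 at 25 °C, then 50 °C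
Reagents that add atoms: none
Why: The organozinc reduces Pd(OAc)2 to a zerovalent palladium–SPhos species that inserts into the C–Br bond of ring B in 8; a benzylic zinc chloride of 14 transmetalates and reductive elimination forms the CH2–ring B bond to give 15, after which the same cycle at the second CH2ZnCl site with another molecule of 8 forms the CH2–ring D bond. The closest known reaction is the Negishi coupling of LiCl-solubilised benzylic zinc chlorides with aryl bromides under Pd(OAc)2 and SPhos, which gives diarylmethanes in the presence of ketones. No ring is closed and no stereocentre is created, so no mode of cyclisation or element of stereocontrol is involved. The step needs chemoselectivity for C–Br over five ketone and vinylogous-ester carbonyls and reactivity at a bromide flanked by two alkoxy groups; the first should follow from the low carbonyl reactivity of benzylic zinc halides, the second from the bulky, electron-rich biarylphosphine, while the CH2 spacer keeps the two crowded rings apart during reductive elimination. Because the ring carbon is the electrophile and the bridge carbon the nucleophile, and every oxygen is capped, neither partner nor product can shed a ring by retro-Michael cleavage, so the A–B–C–D–E order is fixed by the coupling itself. The slight excess of 8 is meant to ensure that both zinc sites meet a bromide before they are lost.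

Step 12
Reactants: 16 trideca-O-methoxymethyl pentaalbaspidin BBBBB
Product: 17 pentaalbaspidin BBBBB
Conditions: HCl (3 M) in MeOH–THF, rt to 40 °C
Reagents that add atoms: none
Why: Acid-catalysed acetal exchange with methanol removes the nine aryl MOM ethers and the four MOM enol ethers of rings A and E, and since every ring carbon is substituted the methoxymethyl cation has no carbon to re-alkylate.

**Compound list**

1 | 1-(2,4,6-trihydroxyphenyl)butan-1-one (butyrylphloroglucinol) | CCCC(=O)c1c(O)cc(O)cc1O | starting material
2 | 1-(2,4,6-trihydroxy-3-methylphenyl)butan-1-one (3-methylbutyrylphloroglucinol) | CCCC(=O)c1c(O)cc(O)c(C)c1O | intermediate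
3 | 2-butanoyl-3,5-dihydroxy-6,6-dimethylcyclohexa-2,4-dien-1-one (butyrylfilicinic acid, ring A) | CCCC(=O)C1=C(O)C=C(O)C(C)(C)C1=O | intermediate
4 | 1-(3-bromo-2,4,6-trihydroxyphenyl)butan-1-one | CCCC(=O)c1c(O)cc(O)c(Br)c1O | intermediate
5 | 1-{3-bromo-5-[(dimethylamino)methyl]-2,4,6-trihydroxyphenyl}butan-1-one (ring B Mannich base) | CCCC(=O)c1c(O)c(CN(C)C)c(O)c(Br)c1O | intermediate
6 | 2-bromo-4-butanoyl-3,5-dihydroxy-6-methylidenecyclohexa-2,4-dien-1-one (ring B ortho-quinone methide) | CCCC(=O)C1=C(O)C(=C)C(=O)C(Br)=C1O | intermediate
7 | 2-butanoyl-4-[(3-bromo-5-butanoyl-2,4,6-trihydroxyphenyl)methyl]-3,5-dihydroxy-6,6-dimethylcyclohexa-2,4-dien-1-one (bromo A–B dimer) | CCCC(=O)C1=C(O)C(Cc2c(O)c(Br)c(O)c(C(=O)CCC)c2O)=C(O)C(C)(C)C1=O | intermediate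
8 | 2-butanoyl-4-{[3-bromo-5-butanoyl-2,4,6-tris(methoxymethoxy)phenyl]methyl}-3,5-bis(methoxymethoxy)-6,6-dimethylcyclohexa-2,4-dien-1-one (penta-O-methoxymethyl bromo A–B dimer) | CCCC(=O)C1=C(OCOC)C(Cc2c(OCOC)c(Br)c(OCOC)c(C(=O)CCC)c2OCOC)=C(OCOC)C(C)(C)C1=O | intermediate
9 | 1-{3,5-bis[chloro(methoxy)methyl]-2,4,6-trihydroxyphenyl}butan-1-one (bis(chloro ether), diastereomer mixture whose two centres vanish on hydrolysis) | CCCC(=O)c1c(O)c(C(Cl)OC)c(O)c(C(Cl)OC)c1O | intermediate
10 | 5-butanoyl-2,4,6-trihydroxybenzene-1,3-dicarbaldehyde | CCCC(=O)c1c(O)c(C=O)c(O)c(C=O)c1O | intermediate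
11 | 5-butanoyl-2,4,6-tris(methoxymethoxy)benzene-1,3-dicarbaldehyde | CCCC(=O)c1c(OCOC)c(C=O)c(OCOC)c(C=O)c1OCOC | intermediate
12 | 1-[3,5-bis(hydroxymethyl)-2,4,6-tris(methoxymethoxy)phenyl]butan-1-one | CCCC(=O)c1c(OCOC)c(CO)c(OCOC)c(CO)c1OCOC | intermediate
13 | 1-[3,5-bis(chloromethyl)-2,4,6-tris(methoxymethoxy)phenyl]butan-1-one | CCCC(=O)c1c(OCOC)c(CCl)c(OCOC)c(CCl)c1OCOC | intermediate
14 | ring C bis(benzylic zinc chloride): 1-[3,5-bis(chlorozinciomethyl)-2,4,6-tris(methoxymethoxy)phenyl]butan-1-one, LiCl-complexed in THF | CCCC(=O)c1c(OCOC)c(C[Zn]Cl)c(OCOC)c(C[Zn]Cl)c1OCOC | intermediate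
15 | mono-coupled A–B–C benzylic zinc chloride (ring C carries one CH2–ring B bond and one CH2ZnCl group) | CCCC(=O)C1=C(OCOC)C(Cc2c(OCOC)c(Cc3c(OCOC)c(C[Zn]Cl)c(OCOC)c(C(=O)CCC)c3OCOC)c(OCOC)c(C(=O)CCC)c2OCOC)=C(OCOC)C(C)(C)C1=O | intermediate
16 | trideca-O-methoxymethyl pentaalbaspidin BBBBB | CCCC(=O)C1=C(OCOC)C(Cc2c(OCOC)c(Cc3c(OCOC)c(Cc4c(OCOC)c(CC5=C(OCOC)C(C)(C)C(=O)C(C(=O)CCC)=C5OCOC)c(OCOC)c(C(=O)CCC)c4OCOC)c(OCOC)c(C(=O)CCC)c3OCOC)c(OCOC)c(C(=O)CCC)c2OCOC)=C(OCOC)C(C)(C)C1=O | intermediate
17 | pentaalbaspidin BBBBB | CCCC(=O)C1=C(O)C(Cc2c(O)c(Cc3c(O)c(Cc4c(O)c(CC5=C(O)C(C)(C)C(=O)C(C(=O)CCC)=C5O)c(O)c(C(=O)CCC)c4O)c(O)c(C(=O)CCC)c3O)c(O)c(C(=O)CCC)c2O)=C(O)C(C)(C)C1=O | target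

**Step count**

Total: 12 steps. Longest linear sequence: 7 steps (steps 6, 7, 8, 9, 10, 11, 12 from butyrylphloroglucinol).

**Steps most likely to fail**

Step 11. The benzylic zinc sites may be lost by protonation or Wurtz-type homocoupling faster than the crowded partners couple, which would stop chain growth after the first coupling. The fallback sets out from 8 and 13 and returns at 16. Bromide 8 would be borylated (B2pin2, Pd(OAc)2, SPhos, KOAc, dioxane, 80 °C; Miyaura borylation) to the aryl pinacol boronate F1. Two equivalents of it would then be joined to the bis(benzylic chloride) 13 (Pd(OAc)2, SPhos, anhydrous K3PO4, toluene, 80 °C; benzylic Suzuki–Miyaura coupling). The same two bonds are formed, but the nucleophile is then a storable boronate and the bridge carbon the electrophile, so no organozinc has to survive.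

Step 5. The polyanion of 7 may undergo retro-Michael cleavage and exchange of the A–B bridge before it is capped, and O-alkylation of ring A may be spread over several enol oxygens. The fallback sets out from 4 and 14, uses 3, and returns at 17; it keeps the filicinic rings out of all protection chemistry.
- Bromide 4 would be converted into 1-[3-bromo-2,4,6-tris(methoxymethoxy)phenyl]butan-1-one F2 (NaH, MOMCl, DMF, 0 °C).
- Two equivalents of F2 would be coupled with 14 under the conditions of step 11 to the nona-O-methoxymethyl B–C–D trimer F3.
- HCl in MeOH would release the free B–C–D trimer F4.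
- Its two remaining ring CH positions would be bridged to two molecules of 3 with aqueous formaldehyde in cold dilute aqueous KOH for a short time (classical formaldehyde condensation through the ring A methylidene triketone), giving 17.

Step 4. Quinone methide 6 may be captured by Mannich base 5 itself, or the product bridge may re-open at 90 °C, so that symmetrical dimers accumulate. The fallback sets out from 3 and 4 and returns at 7, with the roles of the rings exchanged. Acid 3 would be aminomethylated (aq. CH2O, Me2NH, EtOH, 0 °C) to the ring A Mannich base F5. This vinylogous acid should lose dimethylamine near room temperature. Stirred with an excess of 4 in MeCN at 25 to 40 °C, the resulting ring A methylidene triketone would be trapped by the single free ring carbon of 4, at a temperature where the new bridge should not re-open.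

**Further compounds**

F1 | step 11 | 2-butanoyl-4-{[3-butanoyl-2,4,6-tris(methoxymethoxy)-5-(4,4,5,5-tetramethyl-1,3,2-dioxaborolan-2-yl)phenyl]methyl}-3,5-bis(methoxymethoxy)-6,6-dimethylcyclohexa-2,4-dien-1-one (aryl pinacol boronate) | CCCC(=O)C1=C(OCOC)C(Cc2c(OCOC)c(B3OC(C)(C)C(C)(C)O3)c(OCOC)c(C(=O)CCC)c2OCOC)=C(OCOC)C(C)(C)C1=O
F2 | step 5 | 1-[3-bromo-2,4,6-tris(methoxymethoxy)phenyl]butan-1-one | CCCC(=O)c1c(OCOC)cc(OCOC)c(Br)c1OCOC
F3 | step 5 | nona-O-methoxymethyl B–C–D trimer, 1-[3,5-bis({3-butanoyl-2,4,6-tris(methoxymethoxy)phenyl}methyl)-2,4,6-tris(methoxymethoxy)phenyl]butan-1-one | CCCC(=O)c1c(OCOC)cc(OCOC)c(Cc2c(OCOC)c(Cc3c(OCOC)cc(OCOC)c(C(=O)CCC)c3OCOC)c(OCOC)c(C(=O)CCC)c2OCOC)c1OCOC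
F4 | step 5 | free B–C–D trimer, 1-{3,5-bis[(3-butanoyl-2,4,6-trihydroxyphenyl)methyl]-2,4,6-trihydroxyphenyl}butan-1-one | CCCC(=O)c1c(O)cc(O)c(Cc2c(O)c(Cc3c(O)cc(O)c(C(=O)CCC)c3O)c(O)c(C(=O)CCC)c2O)c1O
F5 | step 4 | 2-butanoyl-4-[(dimethylamino)methyl]-3,5-dihydroxy-6,6-dimethylcyclohexa-2,4-dien-1-one (ring A Mannich base) | CCCC(=O)C1=C(O)C(CN(C)C)=C(O)C(C)(C)C1=O
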